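**Retrosynthetic overview**

- The target, a dodecaphenol, comes from one global O-dealkylation of a pentamer in which ring B carries one free OH and one OEt and the ten other hydroxyls are OMe.
- Ring B is the only ring built, and it is built last. It is a benzene ring with free hydroxyls on C-1 and C-3, the ether oxygen to ring C on C-2 between them, the ether oxygen to ring A on C-5 (para to C-2), and CH at C-4 and C-6. This resorcinol with two para-disposed aryloxy groups is what a cyclobutenone–ynol ether benzannulation delivers. The ring A aryl ynol ether supplies C-5 (with its oxygen) and C-6; a 3-ethoxy-4-aryloxycyclobutenone carrying rings C, D and E supplies C-1 to C-4.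
- The cyclobutenone comes from a [2+2] cycloaddition of ethoxyacetylene with the aryloxyketene of the ring C–D–E aryloxyacetic acid. The ynol ether comes from 2,4,6-trimethoxyphenol through its 1,2-dichlorovinyl ether.
- The ring C–D–E phenol comes from a benzyl-protected ring C phenol by two rounds of SNAr on 4-fluoro-2,6-dimethoxybenzaldehyde, each followed by Baeyer–Villiger oxidation. Rings A, C, D and E are bought as benzene rings.

Key step: step 14

Remark: the target has no stereocentre and no stereogenic double bond, so only regiochemistry has to be controlled; the cyclobutenone of the key step is made and used as the racemate.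

**Route**

Step 1
Reactants: 1 2,4,6-trimethoxybenzaldehyde
Product: 3 2,4,6-trimethoxyphenol, via 2,4,6-trimethoxyphenyl formate 2 (not isolated)
Conditions: mCPBA, CH2Cl2, 0 °C to rt; then K2CO3 (cat.), MeOH, rt, under argon
Reagents that add atoms: mCPBA (3-chloroperoxybenzoic acid), O=C(OO)c1cccc(Cl)c1
Why: Baeyer–Villiger oxidation, in which the electron-rich trimethoxyphenyl group migrates in preference to hydrogen, followed by mild methanolysis of the aryl formate.

Step 2
Reactants: 3 2,4,6-trimethoxyphenol; 4 trichloroethylene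
Product: 6 2-[(E)-1,2-dichlorovinyloxy]-1,3,5-trimethoxybenzene, via dichloroacetylene 5 (not isolated)
Conditions: K2CO3, DMF, 70 °C
Reagents that add atoms: none
Why: Base eliminates HCl from trichloroethylene and the phenoxide adds anti to the dichloroacetylene formed (nucleophilic addition to a haloalkyne), the standard entry to aryl (E)-1,2-dichlorovinyl ethers, which also sets the E geometry.

Step 3
Reactants: 6 2-[(E)-1,2-dichlorovinyloxy]-1,3,5-trimethoxybenzene
Product: 9 2-ethynyloxy-1,3,5-trimethoxybenzene (ring A ynol ether), via chloroethynyl ether 7 (not isolated), via lithium acetylide 8 (not isolated)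
Conditions: n-BuLi (2.2 equiv), THF, −78 to −40 °C; then H2O, −78 °C; quick filtration through Et3N-deactivated silica, stored cold in toluene
Reagents that add atoms: none
Why: Deprotonation and elimination of LiCl give the chloroalkynyl ether, lithium–chlorine exchange gives the acetylide and protonation gives the terminal ynol ether (the dichlorovinyl ether route to ynol ethers), all of which outrun ring lithiation at −78 °C.

Step 4
Reactants: 10 2-hydroxy-4,6-dimethoxybenzaldehyde
Product: 11 2-benzyloxy-4,6-dimethoxybenzaldehyde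
Conditions: BnBr, K2CO3, DMF, 60 °C
Reagents that add atoms: benzyl bromide, BrCc1ccccc1
Why: Williamson ether synthesis that masks the future ring C to ring B oxygen as a benzyl ether, which survives peracid, base and SNAr conditions and is later removed without touching methyl ethers.

Step 5
Reactants: 11 2-benzyloxy-4,6-dimethoxybenzaldehyde
Product: 13 2-benzyloxy-4,6-dimethoxyphenol (ring C phenol), via aryl formate 12 (not isolated)
Conditions: mCPBA, CH2Cl2, 0 °C to rt; then K2CO3 (cat.), MeOH, rt, under argon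
Reagents that add atoms: mCPBA (3-chloroperoxybenzoic acid), O=C(OO)c1cccc(Cl)c1
Why: Baeyer–Villiger oxidation with migration of the electron-rich aryl group and methanolysis of the formate turn the formyl carbon into the phenol oxygen that will bond to ring D.

Step 6
Reactants: 13 2-benzyloxy-4,6-dimethoxyphenol; 14 4-fluoro-2,6-dimethoxybenzaldehyde
Product: 15 4-(2-benzyloxy-4,6-dimethoxyphenoxy)-2,6-dimethoxybenzaldehyde (rings C–D aldehyde)
Conditions: Cs2CO3, DMSO, 110 °C, under argon
Reagents that add atoms: none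
Why: SNAr through a Meisenheimer intermediate stabilised by the para formyl group; the attacked carbon has only hydrogens beside it, so the doubly ortho-substituted phenoxide is accepted, and both methoxy groups are meta to fluorine and do not deactivate it by resonance.

Step 7
Reactants: 15 4-(2-benzyloxy-4,6-dimethoxyphenoxy)-2,6-dimethoxybenzaldehyde
Product: 17 4-(2-benzyloxy-4,6-dimethoxyphenoxy)-2,6-dimethoxyphenol, via aryl formate 16 (not isolated)
Conditions: mCPBA, CH2Cl2, 0 °C to rt; then K2CO3 (cat.), MeOH, rt, under argon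
Reagents that add atoms: mCPBA (3-chloroperoxybenzoic acid), O=C(OO)c1cccc(Cl)c1
Why: Baeyer–Villiger oxidation of the 2,6-dimethoxybenzaldehyde unit and formate methanolysis unveil the ring D hydroxyl flanked by two methoxy groups.

Step 8
Reactants: 17 4-(2-benzyloxy-4,6-dimethoxyphenoxy)-2,6-dimethoxyphenol; 14 4-fluoro-2,6-dimethoxybenzaldehyde
Product: 18 4-[4-(2-benzyloxy-4,6-dimethoxyphenoxy)-2,6-dimethoxyphenoxy]-2,6-dimethoxybenzaldehyde
Conditions: Cs2CO3, DMSO, 110 °C, under argon
Reagents that add atoms: none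
Why: A second SNAr of the same kind as step 6 places the hindered ring D oxygen on the unhindered, aldehyde-activated carbon of the ring E precursor.

Step 9
Reactants: 18 4-[4-(2-benzyloxy-4,6-dimethoxyphenoxy)-2,6-dimethoxyphenoxy]-2,6-dimethoxybenzaldehyde
Product: 20 4-[4-(2-benzyloxy-4,6-dimethoxyphenoxy)-2,6-dimethoxyphenoxy]-2,6-dimethoxyphenol, via aryl formate 19 (not isolated)
Conditions: mCPBA, CH2Cl2, 0 °C to rt; then K2CO3 (cat.), MeOH, rt, under argon
Reagents that add atoms: mCPBA (3-chloroperoxybenzoic acid), O=C(OO)c1cccc(Cl)c1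
Why: Baeyer–Villiger oxidation and formate methanolysis convert the formyl group into the third oxygen of ring E.

Step 10
Reactants: 20 4-[4-(2-benzyloxy-4,6-dimethoxyphenoxy)-2,6-dimethoxyphenoxy]-2,6-dimethoxyphenol
Product: 21 1-benzyloxy-2-[3,5-dimethoxy-4-(3,4,5-trimethoxyphenoxy)phenoxy]-3,5-dimethoxybenzene
Conditions: MeI, K2CO3, acetone, reflux
Reagents that add atoms: iodomethane, CI
Why: Williamson methylation of the only free phenol completes the 3,4,5-trimethoxyphenyl ring E.

Step 11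
Reactants: 21 1-benzyloxy-2-[3,5-dimethoxy-4-(3,4,5-trimethoxyphenoxy)phenoxy]-3,5-dimethoxybenzene
Product: 22 2-[3,5-dimethoxy-4-(3,4,5-trimethoxyphenoxy)phenoxy]-3,5-dimethoxyphenol (rings C–D–E phenol)
Conditions: H2 (1 atm), Pd/C, EtOAc/MeOH, rt
Reagents that add atoms: none
Why: Catalytic hydrogenolysis cleaves the benzyl ether only, since diaryl and methyl ethers are inert.

Step 12
Reactants: 22 2-[3,5-dimethoxy-4-(3,4,5-trimethoxyphenoxy)phenoxy]-3,5-dimethoxyphenol; 23 bromoacetic acid
Product: 24 {2-[3,5-dimethoxy-4-(3,4,5-trimethoxyphenoxy)phenoxy]-3,5-dimethoxyphenoxy}acetic acid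
Conditions: NaH (2.5 equiv), THF/DMF, 0 to 60 °C; then aq. HCl
Reagents that add atoms: none
Why: Williamson O-alkylation of the sodium phenoxide by sodium bromoacetate forms the ring C oxygen to carbon bond by simple SN2 and brings in the two carbons that become C-1 and C-2 of ring B.

Step 13
Reactants: 24 {2-[3,5-dimethoxy-4-(3,4,5-trimethoxyphenoxy)phenoxy]-3,5-dimethoxyphenoxy}acetic acid; 25 ethoxyacetylene
Product: 28 racemic 3-ethoxy-4-{2-[3,5-dimethoxy-4-(3,4,5-trimethoxyphenoxy)phenoxy]-3,5-dimethoxyphenoxy}cyclobut-2-en-1-one, via acid chloride 26 (not isolated), via aryloxyketene 27 (not isolated)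
Conditions: (COCl)2, DMF (cat.), CH2Cl2, 0 °C to rt, evaporate; then 25 (4 equiv), Et3N (slow addition), CH2Cl2, 0 °C to rt; Et3N-deactivated silica
Reagents that add atoms: none
Why: Et3N dehydrochlorinates the acid chloride to the aryloxyketene, which is trapped in a thermal [2+2] ketene–alkyne cycloaddition where the ketene carbonyl carbon bonds to the unsubstituted nucleophilic carbon of ethoxyacetylene, giving the 3-ethoxy-4-aryloxy pattern; the C-4 stereocentre forms as a racemate and is destroyed in step 14.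

Step 14
Reactants: 28 racemic 3-ethoxy-4-{2-[3,5-dimethoxy-4-(3,4,5-trimethoxyphenoxy)phenoxy]-3,5-dimethoxyphenoxy}cyclobut-2-en-1-one; 9 2-ethynyloxy-1,3,5-trimethoxybenzene
Product: 33 2-{2-[3,5-dimethoxy-4-(3,4,5-trimethoxyphenoxy)phenoxy]-3,5-dimethoxyphenoxy}-3-ethoxy-5-(2,4,6-trimethoxyphenoxy)phenol, via vinylketene 29 (not isolated), via 4-alkenylcyclobutenone 30 (not isolated), via dienylketene 31 (not isolated), via cyclohexadienone 32 (not isolated)
Conditions: 28 added slowly to 9 in degassed toluene, 80 °C; then 110 °C, sealed tube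
Reagents that add atoms: none
Why: Proposed new method: Four-electron electrocyclic opening of 28 gives vinylketene 29, whose ketene C=C adds ynol ether 9 in a [2+2] cycloaddition (new bonds C-4 to C-5 and C-6 to C-1 of ring B) to give cyclobutenone 30; a second four-electron opening gives dienylketene 31, six-electron electrocyclisation re-joins C-1 to C-2 to give cyclohexadienone 32, and enolisation gives phenol 33. The closest known reaction type is the Danheiser benzannulation of cyclobutenones with alkoxy- and siloxyalkynes, which has not been run with an aryl ynol ether or a 4-aryloxycyclobutenone; the aryloxy oxygen, on an electron-rich trimethoxyphenyl ring, should still polarise the alkyne enough, and without a β-hydrogen the ynol ether cannot fragment by a retro-ene path at these temperatures. The six-membered ring B closes by a thermally allowed disrotatory six-electron electrocyclisation, reached because the reversible cyclobutenone opening funnels material through the dienylketene isomer with the ketene and the ethoxyvinyl group cis on the central double bond. No stereocentre remains, since the sp3 carbons of 30 and 32 become aromatic carbons. The selectivity needed is the regiochemistry of the [2+2] step, secured by the polarisation of both partners: the unsubstituted nucleophilic carbon of 9 bonds to the electrophilic ketene carbonyl carbon, so the ring A oxygen ends meta to the new hydroxyl and para to the ring C oxygen. The step is a pure addition in which 28 and 9 combine one to one with no atom lost, and adding 28 slowly to 9 keeps 29 dilute beside the alkyne so that the ynol ether and not the product phenol intercepts it.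

Step 15
Reactants: 33 2-{2-[3,5-dimethoxy-4-(3,4,5-trimethoxyphenoxy)phenoxy]-3,5-dimethoxyphenoxy}-3-ethoxy-5-(2,4,6-trimethoxyphenoxy)phenol
Product: 34 target dodecaphenol CNP0227069.0
Conditions: BBr3 (excess), CH2Cl2, −78 °C to rt; then MeOH, H2O; Sephadex LH-20 under argon
Reagents that add atoms: none
Why: Lewis acid ether cleavage in which BBr3 coordinates each alkyl aryl ether oxygen and bromide attacks the methyl or ethyl carbon by SN2, while the four diaryl ether bonds have no sp3 carbon and survive.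

**Compound list**

1 | 2,4,6-trimethoxybenzaldehyde | COc1cc(OC)c(C=O)c(OC)c1 | starting material
2 | 2,4,6-trimethoxyphenyl formate | COc1cc(OC)c(OC=O)c(OC)c1 | intermediate (not isolated)
3 | 2,4,6-trimethoxyphenol | COc1cc(OC)c(O)c(OC)c1 | intermediate
4 | trichloroethylene | ClC=C(Cl)Cl | starting material
5 | dichloroacetylene | ClC#CCl | intermediate (not isolated)
6 | 2-[(E)-1,2-dichlorovinyloxy]-1,3,5-trimethoxybenzene | COc1cc(OC)c(O/C(Cl)=C\Cl)c(OC)c1 | intermediate
7 | 2-(chloroethynyloxy)-1,3,5-trimethoxybenzene | COc1cc(OC)c(OC#CCl)c(OC)c1 | intermediate (not isolated)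
8 | lithium (2,4,6-trimethoxyphenoxy)acetylide | COc1cc(OC)c(OC#C[Li])c(OC)c1 | intermediate (not isolated)
9 | 2-ethynyloxy-1,3,5-trimethoxybenzene (ring A ynol ether) | COc1cc(OC)c(OC#C)c(OC)c1 | intermediate
10 | 2-hydroxy-4,6-dimethoxybenzaldehyde | COc1cc(O)c(C=O)c(OC)c1 | starting material
11 | 2-benzyloxy-4,6-dimethoxybenzaldehyde | COc1cc(OCc2ccccc2)c(C=O)c(OC)c1 | intermediate
12 | 2-benzyloxy-4,6-dimethoxyphenyl formate | COc1cc(OCc2ccccc2)c(OC=O)c(OC)c1 | intermediate (not isolated)
13 | 2-benzyloxy-4,6-dimethoxyphenol | COc1cc(OCc2ccccc2)c(O)c(OC)c1 | intermediate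
14 | 4-fluoro-2,6-dimethoxybenzaldehyde | COc1cc(F)cc(OC)c1C=O | starting material
15 | 4-(2-benzyloxy-4,6-dimethoxyphenoxy)-2,6-dimethoxybenzaldehyde | COc1cc(OCc2ccccc2)c(Oc2cc(OC)c(C=O)c(OC)c2)c(OC)c1 | intermediate
16 | 4-(2-benzyloxy-4,6-dimethoxyphenoxy)-2,6-dimethoxyphenyl formate | COc1cc(OCc2ccccc2)c(Oc2cc(OC)c(OC=O)c(OC)c2)c(OC)c1 | intermediate (not isolated)
17 | 4-(2-benzyloxy-4,6-dimethoxyphenoxy)-2,6-dimethoxyphenol | COc1cc(OCc2ccccc2)c(Oc2cc(OC)c(O)c(OC)c2)c(OC)c1 | intermediate
18 | 4-[4-(2-benzyloxy-4,6-dimethoxyphenoxy)-2,6-dimethoxyphenoxy]-2,6-dimethoxybenzaldehyde | COc1cc(OCc2ccccc2)c(Oc2cc(OC)c(Oc3cc(OC)c(C=O)c(OC)c3)c(OC)c2)c(OC)c1 | intermediate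
19 | 4-[4-(2-benzyloxy-4,6-dimethoxyphenoxy)-2,6-dimethoxyphenoxy]-2,6-dimethoxyphenyl formate | COc1cc(OCc2ccccc2)c(Oc2cc(OC)c(Oc3cc(OC)c(OC=O)c(OC)c3)c(OC)c2)c(OC)c1 | intermediate (not isolated)
20 | 4-[4-(2-benzyloxy-4,6-dimethoxyphenoxy)-2,6-dimethoxyphenoxy]-2,6-dimethoxyphenol | COc1cc(OCc2ccccc2)c(Oc2cc(OC)c(Oc3cc(OC)c(O)c(OC)c3)c(OC)c2)c(OC)c1 | intermediate
21 | 1-benzyloxy-2-[3,5-dimethoxy-4-(3,4,5-trimethoxyphenoxy)phenoxy]-3,5-dimethoxybenzene | COc1cc(OCc2ccccc2)c(Oc2cc(OC)c(Oc3cc(OC)c(OC)c(OC)c3)c(OC)c2)c(OC)c1 | intermediate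
22 | 2-[3,5-dimethoxy-4-(3,4,5-trimethoxyphenoxy)phenoxy]-3,5-dimethoxyphenol (rings C–D–E phenol) | COc1cc(O)c(Oc2cc(OC)c(Oc3cc(OC)c(OC)c(OC)c3)c(OC)c2)c(OC)c1 | intermediate
23 | bromoacetic acid | OC(=O)CBr | starting material
24 | {2-[3,5-dimethoxy-4-(3,4,5-trimethoxyphenoxy)phenoxy]-3,5-dimethoxyphenoxy}acetic acid | COc1cc(OCC(O)=O)c(Oc2cc(OC)c(Oc3cc(OC)c(OC)c(OC)c3)c(OC)c2)c(OC)c1 | intermediate
25 | ethoxyacetylene | CCOC#C | starting material
26 | {2-[3,5-dimethoxy-4-(3,4,5-trimethoxyphenoxy)phenoxy]-3,5-dimethoxyphenoxy}acetyl chloride | COc1cc(OCC(Cl)=O)c(Oc2cc(OC)c(Oc3cc(OC)c(OC)c(OC)c3)c(OC)c2)c(OC)c1 | intermediate (not isolated)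
27 | {2-[3,5-dimethoxy-4-(3,4,5-trimethoxyphenoxy)phenoxy]-3,5-dimethoxyphenoxy}ketene | COc1cc(OC=C=O)c(Oc2cc(OC)c(Oc3cc(OC)c(OC)c(OC)c3)c(OC)c2)c(OC)c1 | intermediate (not isolated)
28 | racemic 3-ethoxy-4-{2-[3,5-dimethoxy-4-(3,4,5-trimethoxyphenoxy)phenoxy]-3,5-dimethoxyphenoxy}cyclobut-2-en-1-one | CCOC1=CC(=O)C1Oc1cc(OC)cc(OC)c1Oc1cc(OC)c(Oc2cc(OC)c(OC)c(OC)c2)c(OC)c1 | intermediate
29 | 3-ethoxy-4-(rings C–D–E aryloxy)buta-1,3-dien-1-one, aryloxy group trans to the ketene-bearing carbon (vinylketene) | O=C=C/C(OCC)=C/Oc1cc(OC)cc(OC)c1Oc1cc(OC)c(Oc2cc(OC)c(OC)c(OC)c2)c(OC)c1 | intermediate (not isolated)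
30 | racemic 4-[1-ethoxy-2-(rings C–D–E aryloxy)vinyl]-3-(2,4,6-trimethoxyphenoxy)cyclobut-2-en-1-one | O=C1C=C(Oc2c(OC)cc(OC)cc2OC)C1/C(OCC)=C/Oc1cc(OC)cc(OC)c1Oc1cc(OC)c(Oc2cc(OC)c(OC)c(OC)c2)c(OC)c1 | intermediate (not isolated)
31 | 5-ethoxy-6-(rings C–D–E aryloxy)-3-(2,4,6-trimethoxyphenoxy)hexa-1,3,5-trien-1-one, ketene carbon and ethoxyvinyl group cis on the central double bond (dienylketene) | O=C=C/C(Oc1c(OC)cc(OC)cc1OC)=C\C(OCC)=C\Oc1cc(OC)cc(OC)c1Oc1cc(OC)c(Oc2cc(OC)c(OC)c(OC)c2)c(OC)c1 | intermediate (not isolated)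
32 | racemic 5-ethoxy-6-(rings C–D–E aryloxy)-3-(2,4,6-trimethoxyphenoxy)cyclohexa-2,4-dien-1-one | O=C1C=C(Oc2c(OC)cc(OC)cc2OC)C=C(OCC)C1Oc1cc(OC)cc(OC)c1Oc1cc(OC)c(Oc2cc(OC)c(OC)c(OC)c2)c(OC)c1 | intermediate (not isolated)
33 | 2-{2-[3,5-dimethoxy-4-(3,4,5-trimethoxyphenoxy)phenoxy]-3,5-dimethoxyphenoxy}-3-ethoxy-5-(2,4,6-trimethoxyphenoxy)phenol | CCOc1cc(Oc2c(OC)cc(OC)cc2OC)cc(O)c1Oc1cc(OC)cc(OC)c1Oc1cc(OC)c(Oc2cc(OC)c(OC)c(OC)c2)c(OC)c1 | intermediate
34 | CNP0227069.0, pentameric phloroglucinol aryl ether with twelve free hydroxyls | Oc1cc(O)c(Oc2cc(O)c(Oc3cc(O)cc(O)c3Oc3cc(O)c(Oc4cc(O)c(O)c(O)c4)c(O)c3)c(O)c2)c(O)c1 | target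

**Step count**

Total: 15 steps. Longest linear sequence: 12 steps (10 to 34, steps 4 to 15); the ring A branch (steps 1 to 3) joins at step 14.

**Steps most likely to fail**

1. Step 14 (proposed new method). The aryl ynol ether is a weaker ketenophile than the alkyl and silyl ynol ethers used so far. Vinylketene 29 may therefore be lost to oligomerisation, to acylation of the product phenol, or to attack on the electron-rich ring C before the [2+2] step occurs; the terminal ynol ether may also polymerise on heating.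
 Fallback by known chemistry, setting out from 3 and 14 and coming back to the route at 34: the chain is grown from the ring A end by the SNAr and Baeyer–Villiger sequence already used in steps 5 to 10. Cs2CO3 in DMSO joins 3 to 14 to give 2,6-dimethoxy-4-(2,4,6-trimethoxyphenoxy)benzaldehyde F1. mCPBA converts it into 2,6-dimethoxy-4-(2,4,6-trimethoxyphenoxy)phenyl formate F2, which is methanolysed to 2,6-dimethoxy-4-(2,4,6-trimethoxyphenoxy)phenol F3. SNAr of F3 on commercial 2-fluoro-4,6-dimethoxybenzaldehyde, whose fluorine is ortho to the formyl group, gives the rings A–B–C aldehyde F4. Its formyl carbon is the future ring C carbon that bonds to the ring D oxygen; oxidation gives the rings A–B–C formate F5 and methanolysis gives the rings A–B–C phenol F6. A round with 14 gives the rings A–B–C–D aldehyde F7, the rings A–B–C–D formate F8 and the rings A–B–C–D phenol F9. A further round with 14 gives the five-ring aldehyde F10, the five-ring formate F11 and the five-ring phenol F12. MeI and K2CO3 then give the dodecamethyl ether of the target F13, and BBr3 in CH2Cl2 cleaves all twelve methyl ethers to give 34.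

2. Step 13. The aryloxyketene may dimerise, or the acid chloride may close onto ring C by Friedel–Crafts acylation, before ethoxyacetylene adds; the acid-labile ethoxycyclobutenone may also hydrolyse on isolation.
 Fallback, setting out from 22 and 9 and coming back at 33: the vinylketene is made without the cyclobutenone. Phenol 22 is alkylated with commercial ethyl (E)-4-bromo-3-ethoxybut-2-enoate (K2CO3, acetone) to give the ethyl (E)-4-aryloxy-3-ethoxybut-2-enoate F14. LiOH in THF/H2O gives the (E)-4-aryloxy-3-ethoxybut-2-enoic acid F15, and (COCl)2 with catalytic DMF gives the (E)-4-aryloxy-3-ethoxybut-2-enoyl chloride F16. Et3N in the presence of 9 effects 1,4-dehydrochlorination, a known way to vinylketenes from α,β-unsaturated acid chlorides, and should give 29 directly. Ynol ether 9 traps it as 30, and heating in toluene carries 30 through 31 and 32 to 33.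

3. Step 6 (the same reaction recurs in step 8). The formyl group, weakened as an acceptor by two ortho methoxy donors, may activate the fluoroarene too little, so that substitution is slow and air oxidation of the very electron-rich phenoxide competes at the temperature required.
 Fallback, setting out from 13 and coming back at 15: the bond is made by copper catalysis instead of SNAr, with no compound outside the list formed (F0). Phenol 13 and commercial 4-bromo-2,6-dimethoxybenzaldehyde are coupled in an Ullmann diaryl ether synthesis (CuI, picolinic acid, K3PO4, DMSO, 90 °C), conditions suited to ortho-disubstituted phenols and unhindered aryl bromides, to give 15.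

**Further compounds**

F1 | step 14 | 2,6-dimethoxy-4-(2,4,6-trimethoxyphenoxy)benzaldehyde | COc1cc(OC)c(Oc2cc(OC)c(C=O)c(OC)c2)c(OC)c1
F2 | step 14 | 2,6-dimethoxy-4-(2,4,6-trimethoxyphenoxy)phenyl formate | COc1cc(OC)c(Oc2cc(OC)c(OC=O)c(OC)c2)c(OC)c1
F3 | step 14 | 2,6-dimethoxy-4-(2,4,6-trimethoxyphenoxy)phenol | COc1cc(OC)c(Oc2cc(OC)c(O)c(OC)c2)c(OC)c1
F4 | step 14 | 2-[2,6-dimethoxy-4-(2,4,6-trimethoxyphenoxy)phenoxy]-4,6-dimethoxybenzaldehyde (rings A–B–C aldehyde) | COc1cc(OC)c(Oc2cc(OC)c(Oc3cc(OC)cc(OC)c3C=O)c(OC)c2)c(OC)c1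
F5 | step 14 | 2-[2,6-dimethoxy-4-(2,4,6-trimethoxyphenoxy)phenoxy]-4,6-dimethoxyphenyl formate (rings A–B–C formate) | COc1cc(OC)c(Oc2cc(OC)c(Oc3cc(OC)cc(OC)c3OC=O)c(OC)c2)c(OC)c1
F6 | step 14 | 2-[2,6-dimethoxy-4-(2,4,6-trimethoxyphenoxy)phenoxy]-4,6-dimethoxyphenol (rings A–B–C phenol) | COc1cc(OC)c(Oc2cc(OC)c(Oc3cc(OC)cc(OC)c3O)c(OC)c2)c(OC)c1
F7 | step 14 | rings A–B–C–D aldehyde, 4-aryloxy-2,6-dimethoxybenzaldehyde | COc1cc(OC)c(Oc2cc(OC)c(Oc3cc(OC)cc(OC)c3Oc3cc(OC)c(C=O)c(OC)c3)c(OC)c2)c(OC)c1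
F8 | step 14 | rings A–B–C–D formate | COc1cc(OC)c(Oc2cc(OC)c(Oc3cc(OC)cc(OC)c3Oc3cc(OC)c(OC=O)c(OC)c3)c(OC)c2)c(OC)c1
F9 | step 14 | rings A–B–C–D phenol | COc1cc(OC)c(Oc2cc(OC)c(Oc3cc(OC)cc(OC)c3Oc3cc(OC)c(O)c(OC)c3)c(OC)c2)c(OC)c1
F10 | step 14 | five-ring aldehyde, ring E as 4-aryloxy-2,6-dimethoxybenzaldehyde | COc1cc(OC)c(Oc2cc(OC)c(Oc3cc(OC)cc(OC)c3Oc3cc(OC)c(Oc4cc(OC)c(C=O)c(OC)c4)c(OC)c3)c(OC)c2)c(OC)c1
F11 | step 14 | five-ring formate | COc1cc(OC)c(Oc2cc(OC)c(Oc3cc(OC)cc(OC)c3Oc3cc(OC)c(Oc4cc(OC)c(OC=O)c(OC)c4)c(OC)c3)c(OC)c2)c(OC)c1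
F12 | step 14 | five-ring phenol, ring E as 4-aryloxy-2,6-dimethoxyphenol | COc1cc(OC)c(Oc2cc(OC)c(Oc3cc(OC)cc(OC)c3Oc3cc(OC)c(Oc4cc(OC)c(O)c(OC)c4)c(OC)c3)c(OC)c2)c(OC)c1
F13 | step 14 | dodecamethyl ether of the target | COc1cc(OC)c(Oc2cc(OC)c(Oc3cc(OC)cc(OC)c3Oc3cc(OC)c(Oc4cc(OC)c(OC)c(OC)c4)c(OC)c3)c(OC)c2)c(OC)c1
F14 | step 13 | ethyl (E)-3-ethoxy-4-{2-[3,5-dimethoxy-4-(3,4,5-trimethoxyphenoxy)phenoxy]-3,5-dimethoxyphenoxy}but-2-enoate | CCOC(=O)/C=C(/OCC)COc1cc(OC)cc(OC)c1Oc1cc(OC)c(Oc2cc(OC)c(OC)c(OC)c2)c(OC)c1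
F15 | step 13 | (E)-3-ethoxy-4-{2-[3,5-dimethoxy-4-(3,4,5-trimethoxyphenoxy)phenoxy]-3,5-dimethoxyphenoxy}but-2-enoic acid | OC(=O)/C=C(/OCC)COc1cc(OC)cc(OC)c1Oc1cc(OC)c(Oc2cc(OC)c(OC)c(OC)c2)c(OC)c1
F16 | step 13 | (E)-3-ethoxy-4-{2-[3,5-dimethoxy-4-(3,4,5-trimethoxyphenoxy)phenoxy]-3,5-dimethoxyphenoxy}but-2-enoyl chloride | ClC(=O)/C=C(/OCC)COc1cc(OC)cc(OC)c1Oc1cc(OC)c(Oc2cc(OC)c(OC)c(OC)c2)c(OC)c1
F0 | step 6 | none | none
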